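Two reagents compete for one starting material.

the same everywhere: starting material 0.10 M
- green: partner 1.2 equiv; second reagent 4 equiv; capture agent 2 mM; temperature 35 °C; run made earlier
- teal: partner 1.2 equiv; second reagent 2 equiv; capture agent 2 mM; temperature 46 °C; run made earlier
- amber: partner 1.2 equiv; second reagent 8 equiv; capture agent 2 mM; temperature 35 °C; run made earlier
- delta: partner 1.20 equiv (fed, over 1.5 h); second reagent 4.00 equiv; capture agent 2.00 mM; temperature 40 °C; all else is in the flask from the start; the feed brings no volume worth counting; time 4.0 h
- gamma: partner 1.20 equiv; second reagent 4.00 equiv; capture agent 2.00 mM; temperature 40 °C; everything together at the start; time 4.0 h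
- eta: partner 1.20 equiv; second reagent 4.00 equiv (fed, over 1.5 h); capture agent 2.00 mM; the addition at 10 °C, then warmed to 40 °C; the feed brings no volume worth counting; time 4.0 h
- theta: partner 1.20 equiv; second reagent 4.00 equiv (fed, over 1.5 h); capture agent 2.00 mM; temperature 40 °C; all else is in the flask from the start; the feed brings no volume worth counting; time 4.0 h

- green (time / h: target / %, side product / %, starting material / %): 0.333: 3.6, 73.6, 1.7; 0.833: 7.7, 74.3, 0.2; 1.50: 7.7, 76.8, 1.1; 2.50: 9.9, 73.8, 0
- teal (time / h: target / %, side product / %, starting material / %): 0.500: 8.8, 59.7, 0; 1.33: 12.5, 58.7, 0; 2.50: 14.7, 56.5, 0; 4.00: 14.5, 56.7, 0.4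
- amber (time / h: target / %, side product / %, starting material / %): 0.500: 5.8, 86.6, 0; 1.33: 6.5, 83.2, 0.5; 2.50: 5.7, 85.9, 0; 4.00: 7.6, 84.2, 0.3

(readings scatter by 1 percentage point)

- the flask with the highest share of target in target plus side product ("all alike" if they lie within 1.5 percentage points) (delta / gamma / eta / theta / all alike)
- share of target in target plus side product at the end, delta
- share of target in target plus side product at the end, gamma
- share of target in target plus side product at the end, eta
- share of target in target plus side product at the end, theta

Side product stands flat from the first readings, so we take the split as made early. At the first green reading, 0.333 h, starting material reads 1.7% against a scatter of 1 percentage point. Take the last readings, divide side product by the rest of the charge, and divide that by charged second reagent over partner. Green gives 0.845, amber 0.799, teal 0.786; green's reading, s, is our selectivity factor. In green, target is a fraction f = 0.378 of that rest.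

But a feed changes the ratio. We assume the same window as green's first reading, in which 22.2% of a feed enters, and take the mean fed amount as half of that. For theta, ρ, which is s times second reagent over partner, is then 0.313. So we reckon theta's side product as ρ/(1+ρ) = 23.8% and, carrying s and f over from green, its share as 54.7%. For delta, where partner is the fed one, we reckon ρ as 25.4 and the share as 1.47%. No run stands as cold as eta's addition at 10 °C, so we leave eta open.

The forecast says theta: delta 10%, gamma 12.5%, eta 14%, theta 38%, on the ground “Reaction occurs at low reagent concentration”. Our reckoning for theta stands higher.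

The flasks give delta 0.318%, gamma 13.2%, eta 30.3%, theta 64.9%, so theta leads.

    starting material + partner → open intermediate (k = 0.0350 L mol⁻¹ s⁻¹, Ea = 57.0 kJ mol⁻¹)
    second reagent + open intermediate → target (k = 9.70 × 10⁻⁴ L mol⁻¹ s⁻¹, Ea = 81.0 kJ mol⁻¹)
    starting material + second reagent → side product (k = 0.0290 L mol⁻¹ s⁻¹, Ea = 50.0 kJ mol⁻¹)
    open intermediate + capture agent → trapped intermediate (k = 0.00110 L mol⁻¹ s⁻¹, Ea = 52.0 kJ mol⁻¹)
    target ⇌ isomer of the product (K = 1.30, k = 7.00 × 10⁻⁴ s⁻¹, Ea = 101 kJ mol⁻¹, ΔH = 17.0 kJ mol⁻¹)
    (constants at 40 °C)

Now take theta at 0.25 M of starting material, equivalents held. Both steps consuming starting material are bimolecular, so at held equivalents we shorten the window by the concentration ratio, and the mean second reagent over partner in it falls the same way. For this flask we then reckon ρ as 0.125, side product as 11.1% and the share as 75.1%. That flask ends with side product 11.4% and a share of 77.0%.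

All runs were generated by integration on assumed constants, and the scatter is random.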